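**Retrosynthetic overview**

- The route rests on one feature of ring A: C7–OH is the only free hydroxyl, it sits between the C6 and C8 methoxy groups, and it is para to C4a. Two-electron oxidation of this phenol to a quinone monoketal makes the single C–H carbon of the ring (the future C8a, meta to the hydroxyl) an acceptor.
- Target 14 is disconnected at O1–C8a (ring C, the pyranone) to the open 1,3-diketone 10, which carries no 2'-oxygen. The enol oxygen on C2 closes onto C8a, and loss of methanol restores the arene and the C7–OH.
- Diketone 10 comes from its 7-O-benzyl ether 9, made by Claisen condensation (C2–C3 bond) of acetophenone 7 with methyl 4-methoxybenzoate 8.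
- Acetophenone 7 comes from acetosyringone 1 by O-benzylation, ring bromination ortho to the acetyl group, and copper-mediated methoxylation (the future C5–OMe).
- Ring order: rings A and B are bought; ring C is formed last, in the key step.

Key step: step 6

Remark: the target has no stereocentre, so no stereocontrol is needed; the transient adduct 13 is racemic at C8a and that centre is lost on aromatisation.

**Route**

Step 1
Reactants: 1 acetosyringone (4'-hydroxy-3',5'-dimethoxyacetophenone), 2 benzyl bromide
Product: 3 1-(4-(benzyloxy)-3,5-dimethoxyphenyl)ethanone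
Conditions: BnBr, K2CO3, DMF, 60 °C
Reagents that add atoms: benzyl bromide, BrCc1ccccc1
Why: Williamson ether synthesis on the acidic 2,6-dimethoxyphenol should proceed cleanly with carbonate and masks the phenol against oxidation by NBS and against deprotonation in the Claisen step.

Step 2
Reactants: 3 1-(4-(benzyloxy)-3,5-dimethoxyphenyl)ethanone, 4 N-bromosuccinimide
Product: 5 1-(4-(benzyloxy)-2-bromo-3,5-dimethoxyphenyl)ethanone
Conditions: NBS, MeCN, 0 °C to rt, dark
Reagents that add atoms: N-bromosuccinimide, O=C1CCC(=O)N1Br
Why: Electrophilic aromatic substitution should take place at one of the two equivalent free ring carbons, each ortho to one methoxy group and para to the other, and NBS in acetonitrile without acid or light favours nuclear over side-chain bromination.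

Step 3
Reactants: 5 1-(4-(benzyloxy)-2-bromo-3,5-dimethoxyphenyl)ethanone, 6 sodium methoxide
Product: 7 1-(4-(benzyloxy)-2,3,5-trimethoxyphenyl)ethanone
Conditions: NaOMe, CuI (cat.), DMF–MeOH, 100 °C
Reagents that add atoms: sodium methoxide, [Na+].[O-]C
Why: Copper-catalysed Ullmann-type methoxylation of an aryl bromide, assisted by the ortho acetyl group, is the classical way to turn a bromo-oxygenated aryl carbonyl compound into its methoxy analogue, and the benzyl ether is inert to methoxide.

Step 4
Reactants: 7 1-(4-(benzyloxy)-2,3,5-trimethoxyphenyl)ethanone, 8 methyl 4-methoxybenzoate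
Product: 9 1-(4-(benzyloxy)-2,3,5-trimethoxyphenyl)-3-(4-methoxyphenyl)propane-1,3-dione
Conditions: NaH (2.5 equiv), THF, reflux; then aq. HCl
Reagents that add atoms: methyl 4-methoxybenzoate, COC(=O)c1ccc(OC)cc1
Why: In this crossed Claisen condensation the sodium enolate of methyl ketone 7 acylates the non-enolisable ester 8, and deprotonation of the resulting 1,3-diketone drives the equilibrium to product.

Step 5
Reactants: 9 1-(4-(benzyloxy)-2,3,5-trimethoxyphenyl)-3-(4-methoxyphenyl)propane-1,3-dione
Product: 10 1-(4-hydroxy-2,3,5-trimethoxyphenyl)-3-(4-methoxyphenyl)propane-1,3-dione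
Conditions: H2 (1 atm), 10% Pd/C, EtOAc, rt
Reagents that add atoms: none
Why: Hydrogenolysis of the benzyl aryl ether over palladium should free the phenol, while the chelated enol of the diaryl 1,3-diketone and the methyl ethers are not touched at one atmosphere and room temperature.

Step 6
Reactants: 10 1-(4-hydroxy-2,3,5-trimethoxyphenyl)-3-(4-methoxyphenyl)propane-1,3-dione, 11 methanol
Product: 14 7-hydroxy-5,6,8-trimethoxy-2-(4-methoxyphenyl)-4H-chromen-4-one, via quinone monoketal 12 (not isolated), via dienol adduct 13 (not isolated)
Conditions: undivided cell, graphite anode, Pt cathode, LiClO4, MeOH, 0 °C, anode held at the foot of the first oxidation wave of 10 (read from cyclic voltammetry), about 2 F/mol; then current off, AcOH, 0 °C to 40 °C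
Reagents that add atoms: methanol, CO
Why: Proposed new method: two-electron anodic oxidation of the 2,6-dimethoxyphenol unit of 10 (C7–OH between the C6 and C8 methoxy groups) should give a phenoxonium ion that methanol captures at the less crowded methoxy-bearing ortho carbon C8, giving the 6,6-dimethoxycyclohexa-2,4-dienone 12, in which C8a, the only C–H carbon of the ring, is the δ-terminus of the dienone and also β to the C4 ketone. The oxygen of the chelated diketone enol on C2 (the carbon bearing the 4-methoxyphenyl group) should then add to C8a in a 6-endo-trig oxa-conjugate addition (equally an oxa-6π closure of the O=C2–C3=C4–C4a=C8a array), forming O1–C8a and the pyranone ring in dienol 13; ionisation of one C8 methoxy group, helped by the acetic acid added once the current is off, gives an arenium ion stabilised by four oxygens that loses the C8a proton, so ring A rearomatises and the C7 hydroxyl returns. The closest known reactions are the anodic and iodine(III) oxidations of 2-methoxyphenols to masked o-benzoquinones and the addition of nucleophiles to quinone monoketals followed by loss of methanol to a substituted phenol, but their combination into a pyranone-forming cascade from a 1,3-diketone is not established. No stereocentre is set, since the C8a centre of 13 disappears on aromatisation. Three selectivities are needed: oxidation of the phenol before the diketone enol or the anisyl ring, which the lower potential of the trioxygenated phenol and potential control should secure; closure at C8a and not at C5, which is also within six-ring reach but is a hindered vinylogous-ester carbon whose adduct cannot aromatise and can revert, whereas closure at C8a is made irreversible by aromatisation (capture of methanol at C6 instead of C8 leads to the same product, because C8a is then the β-carbon of the dienone); and sparing of the product phenol, which also carries a para carbonyl and two ortho methoxy groups and is expected to be only slightly harder to oxidise because the new O1 is meta to the hydroxyl. For that last reason the charge is limited, the electrolysis is run cold, and the closure is completed only after the current is off.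

**Compound list**

1 | acetosyringone (4'-hydroxy-3',5'-dimethoxyacetophenone) | CC(=O)c1cc(OC)c(O)c(OC)c1 | starting material
2 | benzyl bromide | BrCc1ccccc1 | starting material
3 | 1-(4-(benzyloxy)-3,5-dimethoxyphenyl)ethanone | CC(=O)c1cc(OC)c(OCc2ccccc2)c(OC)c1 | intermediate
4 | N-bromosuccinimide | O=C1CCC(=O)N1Br | starting material
5 | 1-(4-(benzyloxy)-2-bromo-3,5-dimethoxyphenyl)ethanone | CC(=O)c1cc(OC)c(OCc2ccccc2)c(OC)c1Br | intermediate
6 | sodium methoxide | [Na+].[O-]C | starting material
7 | 1-(4-(benzyloxy)-2,3,5-trimethoxyphenyl)ethanone | CC(=O)c1cc(OC)c(OCc2ccccc2)c(OC)c1OC | intermediate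
8 | methyl 4-methoxybenzoate | COC(=O)c1ccc(OC)cc1 | starting material
9 | 1-(4-(benzyloxy)-2,3,5-trimethoxyphenyl)-3-(4-methoxyphenyl)propane-1,3-dione | COc1ccc(C(=O)CC(=O)c2cc(OC)c(OCc3ccccc3)c(OC)c2OC)cc1 | intermediate
10 | 1-(4-hydroxy-2,3,5-trimethoxyphenyl)-3-(4-methoxyphenyl)propane-1,3-dione | COc1ccc(C(=O)CC(=O)c2cc(OC)c(O)c(OC)c2OC)cc1 | intermediate
11 | methanol | CO | starting material
12 | 1-(3,3,5,6-tetramethoxy-4-oxocyclohexa-1,5-dien-1-yl)-3-(4-methoxyphenyl)propane-1,3-dione (quinone monoketal) | COc1ccc(C(=O)CC(=O)C2=CC(OC)(OC)C(=O)C(OC)=C2OC)cc1 | intermediate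
13 | 7-hydroxy-5,6,8,8-tetramethoxy-2-(4-methoxyphenyl)-8,8a-dihydro-4H-chromen-4-one (racemic at C8a) | COc1ccc(C2=CC(=O)C3=C(OC)C(OC)=C(O)C(OC)(OC)C3O2)cc1 | intermediate
14 | 7-hydroxy-5,6,8-trimethoxy-2-(4-methoxyphenyl)-4H-chromen-4-one | COc1ccc(-c2cc(=O)c3c(OC)c(OC)c(O)c(OC)c3o2)cc1 | target

**Step count**

Total steps: 6. Longest linear sequence: 6 steps (1 → 3 → 5 → 7 → 9 → 10 → 14).

**Steps most likely to fail**

1. Step 6 (proposed new method). The enol oxygen may close onto the methoxy-bearing C5 by addition–elimination. The product phenol may be oxidised a second time at the anode. The dienone ketal may also dimerise or hydrolyse before it cyclises. The fallback uses known chemistry and brings in the C8a oxygen through a halide instead of an oxidation. It sets out from 7: ring bromination with NBS in MeCN at the one remaining ring C–H should give 1-(4-(benzyloxy)-2-bromo-3,5,6-trimethoxyphenyl)ethanone F1. Claisen condensation of F1 with 8 (NaH, THF, reflux) should give 1-(4-(benzyloxy)-2-bromo-3,5,6-trimethoxyphenyl)-3-(4-methoxyphenyl)propane-1,3-dione F2. Copper-catalysed intramolecular O-arylation of the diketone enol (CuI, K2CO3, DMF, 110 °C) should close the pyranone to 7-(benzyloxy)-5,6,8-trimethoxy-2-(4-methoxyphenyl)-4H-chromen-4-one F3. Hydrogenolysis (H2, Pd/C, EtOAc, rt) then returns to the route at 14.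

2. Step 3. Reductive loss of bromine under the copper/methoxide conditions, or base-induced self-condensation of the methyl ketone in hot methoxide, may erode the methoxylation. The fallback installs the oxygen through boron. It sets out from 5: Miyaura borylation (B2pin2, PdCl2(dppf), KOAc, dioxane, 90 °C) should give 1-(4-(benzyloxy)-3,5-dimethoxy-2-(4,4,5,5-tetramethyl-1,3,2-dioxaborolan-2-yl)phenyl)ethanone F4. Mild oxidation (NaBO3·4H2O, THF–H2O, rt, chosen to avoid Dakin-type cleavage of the acetyl group) should give 1-(4-(benzyloxy)-2-hydroxy-3,5-dimethoxyphenyl)ethanone F5. O-Methylation (MeI, K2CO3, acetone, reflux) returns to the route at 7.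

3. Step 2. Bromination may occur at the acetyl methyl group through the enol, or at the benzylic CH2, instead of on the ring. The fallback removes the enolisable ketone before halogenation. It sets out from 3: ketalisation (ethylene glycol, TsOH, toluene, Dean–Stark) should give 2-(4-(benzyloxy)-3,5-dimethoxyphenyl)-2-methyl-1,3-dioxolane F6. NBS in MeCN should then brominate only the ring, giving 2-(4-(benzyloxy)-2-bromo-3,5-dimethoxyphenyl)-2-methyl-1,3-dioxolane F7. Hydrolysis of the ketal (aq. HCl, THF, rt) returns to the route at 5.

**Further compounds**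

F1 | step 6 | 1-(4-(benzyloxy)-2-bromo-3,5,6-trimethoxyphenyl)ethanone | CC(=O)c1c(Br)c(OC)c(OCc2ccccc2)c(OC)c1OC
F2 | step 6 | 1-(4-(benzyloxy)-2-bromo-3,5,6-trimethoxyphenyl)-3-(4-methoxyphenyl)propane-1,3-dione | COc1ccc(C(=O)CC(=O)c2c(Br)c(OC)c(OCc3ccccc3)c(OC)c2OC)cc1
F3 | step 6 | 7-(benzyloxy)-5,6,8-trimethoxy-2-(4-methoxyphenyl)-4H-chromen-4-one | COc1ccc(-c2cc(=O)c3c(OC)c(OC)c(OCc4ccccc4)c(OC)c3o2)cc1
F4 | step 3 | 1-(4-(benzyloxy)-3,5-dimethoxy-2-(4,4,5,5-tetramethyl-1,3,2-dioxaborolan-2-yl)phenyl)ethanone | CC(=O)c1cc(OC)c(OCc2ccccc2)c(OC)c1B1OC(C)(C)C(C)(C)O1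
F5 | step 3 | 1-(4-(benzyloxy)-2-hydroxy-3,5-dimethoxyphenyl)ethanone | CC(=O)c1cc(OC)c(OCc2ccccc2)c(OC)c1O
F6 | step 2 | 2-(4-(benzyloxy)-3,5-dimethoxyphenyl)-2-methyl-1,3-dioxolane | CC1(OCCO1)c1cc(OC)c(OCc2ccccc2)c(OC)c1
F7 | step 2 | 2-(4-(benzyloxy)-2-bromo-3,5-dimethoxyphenyl)-2-methyl-1,3-dioxolane | CC1(OCCO1)c1cc(OC)c(OCc2ccccc2)c(OC)c1Br
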